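**Retrosynthetic overview**
- The dihydropyran ring is opened by a retro oxa-[4+2]: the C8–O and C13–C1′ bonds lead back to an alkylidene triketone (heterodiene) and a caryophyllane dienol whose exocyclic C8=C13 bond is the 2π partner.
- The heterodiene comes from a Knoevenagel condensation of syncarpic acid with isovaleraldehyde; syncarpic acid comes from acetyl-blocked tetra-C-methylation of phloroacetophenone.
- The dienol comes from the C5–O bond construction: oxygen-atom transfer to the strained C4=C5 bond of (−)-β-caryophyllene, then a transposing syn-elimination through C3–H. This step fixes C5 and the (3Z) alkene.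
- Ring order: the cyclobutane and nine-membered rings are bought in β-caryophyllene; the triketone ring is made by dearomatisation (step 1); the dihydropyran ring is closed last (step 4).

Numbering: caryophyllane locants (C12 = methyl on C4, C13 = exocyclic methylene on C8); C1′ = the isobutyl-bearing carbon that comes from the aldehyde carbon.

A test run shows which enantiomer of the phosphoric acid is the matched catalyst in step 4.

**Step 1**
Reactants: 1 2′,4′,6′-trihydroxyacetophenone; 2 iodomethane
Product: 3 acetylsyncarpic acid (2-acetyl-3-hydroxy-4,4,6,6-tetramethylcyclohex-2-ene-1,5-dione)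
Conditions: NaOMe (6 equiv), MeI (6 equiv), MeOH, 0 °C to reflux; then aq. HCl
Reagents that add atoms: iodomethane (2), CI
Why: Exhaustive dearomative C-methylation of the phloroglucinol polyanion (Herzig–Zeisel-type alkylation), in which the acetyl group blocks one ring carbon so that the other two are each methylated twice; no stereocentre is formed.

**Step 2**
Reactants: 3 acetylsyncarpic acid
Product: 4 syncarpic acid (2,2,4,4-tetramethylcyclohexane-1,3,5-trione)
Conditions: 6 M aq. HCl, reflux
Reagents that add atoms: none
Why: Acid-mediated retro-Claisen deacylation, in which water attacks the exocyclic acetyl carbonyl and acetic acid is lost, leaving the acidic cyclic triketone.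

**Step 3**
Reactants: 5 (−)-β-caryophyllene
Product: 7 (1R,3Z,5R,9S)-caryophylla-3,8(13)-dien-5-ol, via caryophyllene β-oxide 6 (not isolated)
Conditions: DMDO (1.05 equiv), acetone, −20 °C; evaporate; diethylaluminium 2,2,6,6-tetramethylpiperidide (4 equiv; from 2,2,6,6-tetramethylpiperidine, n-BuLi, Et2AlCl), toluene, 0 °C to rt; aq. potassium sodium tartrate
Reagents that add atoms: dimethyldioxirane, CC1(C)OO1
Why: Electrophilic oxygen transfer (Prilezhaev-type epoxidation) reaches only the strained (E)-C4=C5 bond and only its outer face in the main conformers (β:α about 4:1), which forms the C5–O bond and fixes C5 as R, and the aluminium amide then effects a Yamamoto syn-elimination that removes the C3 proton cis to H5, cleaving C4–O and giving the (3Z)-allylic alcohol without touching C5.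

**Step 4**
Reactants: 4 syncarpic acid; 7 (1R,3Z,5R,9S)-caryophylla-3,8(13)-dien-5-ol; 8 isovaleraldehyde (3-methylbutanal)
Product: 10 tomentodione O, via alkylidene triketone 9 (not isolated)
Conditions: 3,3′-bis(2,4,6-triisopropylphenyl)-1,1′-binaphthyl-2,2′-diyl hydrogen phosphate (10 mol %, enantiomer giving 1′R,8S), 4 Å molecular sieves, toluene, 0 °C to rt
Reagents that add atoms: none
Why: Proposed new method: a chiral phosphoric acid-controlled domino Knoevenagel/inverse-electron-demand oxa-Diels–Alder with an unactivated 1,1-dialkyl alkene, in which the acid first condenses 4 with 8 to heterodiene 9 and then holds 9 by P–OH···O=C while its P=O accepts a hydrogen bond from the C5–OH of 7, so that C13 of the exocyclic alkene adds to one enantiotopic face of the alkylidene carbon (C1′ becomes R) and the C8–O bond closes on the open face of the methylene group (C8 becomes S), while the hindered C3=C4 bond does not compete; the closest known reaction types are the thermal Tietze domino Knoevenagel/hetero-Diels–Alder reaction and phosphoric acid-catalysed [4+2] cycloadditions of ortho-quinone methides with alkenes.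

**Compound list**
1 | 2′,4′,6′-trihydroxyacetophenone (phloroacetophenone) | CC(=O)c1c(O)cc(O)cc1O | starting material
2 | iodomethane | CI | starting material
3 | acetylsyncarpic acid, 2-acetyl-3-hydroxy-4,4,6,6-tetramethylcyclohex-2-ene-1,5-dione | CC(=O)C1=C(O)C(C)(C)C(=O)C(C)(C)C1=O | intermediate
4 | syncarpic acid, 2,2,4,4-tetramethylcyclohexane-1,3,5-trione | CC1(C)C(=O)CC(=O)C(C)(C)C1=O | intermediate
5 | (−)-β-caryophyllene, (1R,4E,9S)-caryophylla-4,8(13)-diene | C/C1=C\CCC(=C)[C@H]2CC(C)(C)[C@@H]2CC1 | starting material
6 | (−)-caryophyllene β-oxide, (1R,4R,5R,9S)-4,5-epoxycaryophyll-8(13)-ene, not isolated | C[C@@]12CC[C@@H]3[C@H](CC3(C)C)C(=C)CC[C@H]1O2 | intermediate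
7 | (1R,3Z,5R,9S)-caryophylla-3,8(13)-dien-5-ol | C/C1=C/C[C@@H]2[C@H](CC2(C)C)C(=C)CC[C@H]1O | intermediate
8 | isovaleraldehyde (3-methylbutanal) | CC(C)CC=O | starting material
9 | 2-(3-methylbutylidene)-4,4,6,6-tetramethylcyclohexane-1,3,5-trione, not isolated | CC(C)CC=C1C(=O)C(C)(C)C(=O)C(C)(C)C1=O | intermediate
10 | tomentodione O: (1R,3Z,5R,8S,9S)-caryophyll-3-en-5-ol whose C8 is the spiro C2 of a (4R)-4-isobutyl-6,6,8,8-tetramethyl-3,4-dihydro-2H-chromene-5,7(6H,8H)-dione (C13 = chromene C3, C1′ = chromene C4, ring O on C8) | C/C1=C/C[C@@H]2[C@H](CC2(C)C)[C@]2(CC[C@H]1O)C[C@@H](CC(C)C)C1=C(O2)C(C)(C)C(=O)C(C)(C)C1=O | target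

**Step count and risks**
Total steps: 4. Longest linear sequence: 3 (steps 1, 2 and 4; the terpene branch is step 3 then step 4).

The three steps most likely to fail are steps 4, 3 and 1.

Step 4 is the new cycloaddition. The acid may fail to override the intrinsic face preferences of 7 and 9 (four diastereomers are possible at C8/C1′), or it may only divert 9 into bis-adducts with 4. The fallback is known chemistry and gives up catalyst control. It sets out from 4, which is condensed with 8 and piperidine (EtOH, rt) to the isolable Mannich base 2-[3-methyl-1-(piperidin-1-yl)butyl]-3-hydroxy-4,4,6,6-tetramethylcyclohex-2-ene-1,5-dione F2. Heating F2 with 7 in toluene at 90 °C releases 9 slowly by loss of piperidine and lets the uncatalysed, substrate-controlled hetero-Diels–Alder reaction run. The route is rejoined at 10 after separation from its C8/C1′ diastereomers by preparative HPLC.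

Step 3 has three weak points. Oxygen transfer is only about 4:1 face-selective, so the C5 epimer of 7 must be removed by chromatography. The aluminium amide might take a C12 methyl proton instead and give the 4(12)-ene. The Lewis-acidic aluminium might trigger transannular attack of C8=C13 on C4. The fallback replaces epoxidation/elimination by a Schenck ene reaction and sets out from 5. Singlet oxygen (O2, tetraphenylporphyrin, visible light, CH2Cl2, −20 °C) adds to C5 with shift of the double bond and gives (1R,3Z,5R,9S)-5-hydroperoxycaryophylla-3,8(13)-diene F1 beside its 4(12)-ene regioisomers. Reduction with PPh3 and chromatography on AgNO3-impregnated silica then return the route to 7.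

Step 1 can stall at tri-C-methylated material or leak into O-methyl ethers. The fallback drops the acyl blocking group and sets out from iodomethane 2. Direct Herzig–Zeisel tetra-C-methylation of unblocked commercial phloroglucinol (NaOMe, MeOH, reflux) gives syncarpic acid in one operation in modest yield. It is freed from tri-, penta- and hexamethyl congeners by bicarbonate extraction and crystallisation. The route is rejoined at 4, step 2 becomes unnecessary, and no compound outside the list is made (F0).

**Further compounds**
F1 | step 3 | (1R,3Z,5R,9S)-5-hydroperoxycaryophylla-3,8(13)-diene | C/C1=C/C[C@@H]2[C@H](CC2(C)C)C(=C)CC[C@H]1OO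
F2 | step 4 | 2-[3-methyl-1-(piperidin-1-yl)butyl]-3-hydroxy-4,4,6,6-tetramethylcyclohex-2-ene-1,5-dione (racemic) | CC(C)CC(N1CCCCC1)C1=C(O)C(C)(C)C(=O)C(C)(C)C1=O
F0 | step 1 | none | none
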